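**Remark on the chemistry (assumption):** the target has no stereocentre, stereoaxis or stereogenic double bond. It is one achiral compound, so "single enantiomer" needs no stereocontrol anywhere in the route.

Ring numbering used throughout: O1, C2 (Br), C3 (Br), C4 (C=O), C5 (Br), C6 (side chain), and C1′ for the CBr2 carbon of the side chain.

## Analysis of the target

The target (10) is a fully substituted monocyclic 4H-pyran-4-one, C8H5Br5O2, whose eight carbons form one unbranched chain (C2 to C6 of the ring, then C1′ to C3′). It is flat and achiral, so the whole problem is one of regiochemistry and oxidation level, not of stereochemistry. The five C–Br bonds are of three kinds. C3 and C5 lie alpha to the C4 carbonyl and are nucleophilic positions that electrophilic bromine can reach. C1′ is a gem-dibromide at the ketone oxidation level next to an electron-poor ring. C2 is the odd one: it carries both the ring oxygen O1 and a bromine, so it sits at the carboxylic acid oxidation level and is a vinylogous acyl bromide, which no electrophilic bromination can install. The C2–Br bond is open to addition–elimination by water, alcohols, amines and foreign halides. The C1′ gem-dibromide loses HBr to base and donates Br+ to enolates and other soft nucleophiles. The hardest single demand is to place Br on C2 and the carbonyl on C4, not the reverse, which would give the isomeric 4-bromo-2-pyranone. This feature, O1 and Br on the same ring carbon C2, invites the strategy: C2 is treated as a former CBr2 carbon that keeps one bromine and gives up the other to close the O1–C2 bond.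

## Retrosynthetic reasoning

**Disconnection 1 (10 to 9), the two C1′–Br bonds.** The C1′ methylene of 9 is the only sp3 C–H position that gives a delocalised radical, being allylic to C5=C6 and vinylogously alpha to C4=O. Both bromines are therefore put in last by radical substitution. The gem-dibromide is left to the end because it would not survive the enolate chemistry that builds the ring.

**Disconnection 2 (9 to 8), the C3–Br and C5–Br bonds.** C3 and C5 are the beta carbons of the two enol ether units O1–C2=C3 and O1–C6=C5 and accept electrophilic bromine. Doing this after ring formation keeps the ring-forming step free of extra halogen. Blocking both ring positions before the radical step leaves C1′ as the only site for further bromination.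

**Disconnection 3 (8 to 4 and 5, through 6 and 7), the O1–C2 and C4–C5 bonds; the key step.** Cutting O1–C2 turns C2 into a 1,1-dibromoalkene carbon and O1 into a ketone enolate oxygen. Cutting C4–C5 separates an acyl bromide (4, three carbons: C2, C3, C4) from a methyl ketone (5, five carbons: C5, C6 and the propyl group, plus O1). The cut is made here because it removes the tautomer ambiguity entirely. The ring oxygen is never a carboxyl oxygen, and C2 must keep exactly one bromine after the other leaves. The forward reaction has to acylate the kinetic enolate 6 on carbon and then let the enolate oxygen of diketonate 7 displace one vinylic bromide in a six-membered closure.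

**Disconnection 4 (4 to 3 to 2 to 1), the acyl C–Br bond, the ester and the C2=C3 double bond.** Acyl bromide 4 comes from acid 3 and this from ester 2. The C2=C3 bond of 2 is cut by a Ramirez dibromo-olefination of the aldehyde group of 1, so that C2 enters the route already at the acid oxidation level with both its bromines. Bromide is used as the only halide from compound 2 onward, so that any addition–elimination at C2 or its precursor carbon is degenerate and cannot scramble halogens.

## Alternatives that were turned down

**Alternative 1:** the textbook route. Disconnect C2–Br to a lactone carbonyl: 4-hydroxy-6-propyl-2H-pyran-2-one A1 (a triketide pyrone, available by known 3,5-dioxo acid chemistry) would be ring-brominated to 3,5-dibromo-4-hydroxy-6-propyl-2H-pyran-2-one A2 and then deoxybrominated with a phosphoryl bromide type reagent. A2 is an ambident vinylogous acid. Activation occurs at the more acidic 4-OH and bromide then attacks C4, which keeps the conjugated lactone. The expected main product is therefore 3,4,5-tribromo-6-propyl-2H-pyran-2-one A3, a constitutional isomer of 9 with Br on C4 and the carbonyl on C2. Nothing in A2 steers the reaction to the 4-pyranone, and the two isomers would be hard to tell apart and to separate. The route is short, but it leaves the one real regiochemical problem of the target to chance.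

**Alternative 2:** disconnect C2–Br to C2–CO2H. 4-Oxo-6-propyl-4H-pyran-2-carboxylic acid A4, made by a Claisen condensation and cyclisation sequence of about four steps, would undergo Hunsdiecker-type radical bromodecarboxylation to give 8. The regiochemistry would be secure. However, an sp2-bound carboxyl radical on an electron-poor ring loses CO2 slowly, so hydrogen abstraction from the activated lateral CH2 competes. The step would also consume as many operations as the whole chosen sequence to 8. It was turned down on mechanism and step economy.

**Alternative 3:** disconnect O1–C2 and C3–C4 as a hetero-Diels–Alder reaction. Thermolysis of 2,2-dimethyl-6-propyl-4H-1,3-dioxin-4-one A5 would give butanoylketene A6, which would add purchased 1,1-dibromoethene A7 to give 2,2-dibromo-6-propyl-2,3-dihydro-4H-pyran-4-one A8; loss of HBr would then give 8. This would be very short. However, acylketenes are electrophilic heterodienes that need electron-rich 2π partners, and A7 is a poor nucleophile. The faster process would be dimerisation of A6 to 3-butanoyl-4-hydroxy-6-propyl-2H-pyran-2-one A9. The cycloaddition would be untested chemistry with a clear competing sink, so the risk was judged not to be repaid.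

Key step: step 4

## Route

Step 1
Reactants: 1 ethyl glyoxylate (ethyl 2-oxoacetate, commercial toluene solution, distilled before use)
Product: 2 ethyl 3,3-dibromoprop-2-enoate
Conditions: CBr4 (2 equiv), PPh3 (4 equiv), CH2Cl2, 0 °C
Reagents that add atoms: carbon tetrabromide, BrC(Br)(Br)Br
Why: Ramirez dibromo-olefination (first stage of the Corey–Fuchs sequence) of an unhindered, non-enolisable aldehyde; the ylide carbon becomes the future C2 with both bromines, and the ester is inert to the ylide.

Step 2
Reactants: 2 ethyl 3,3-dibromoprop-2-enoate
Product: 3 3,3-dibromoprop-2-enoic acid
Conditions: LiOH·H2O (1.2 equiv), THF/H2O 3:1, 0 °C; then 1 M H2SO4 to pH 1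
Reagents that add atoms: lithium hydroxide, [Li+].[OH-]
Why: Saponification by acyl–oxygen cleavage should be faster at 0 °C than conjugate attack at the dibromo carbon, and the carboxylate formed deactivates that carbon; sulfuric acid is used in the work-up to keep chloride out.

Step 3
Reactants: 3 3,3-dibromoprop-2-enoic acid
Product: 4 3,3-dibromoprop-2-enoyl bromide
Conditions: (COBr)2 (1.2 equiv), DMF (cat.), CH2Cl2, 0 °C to rt; volatiles removed, used crude
Reagents that add atoms: oxalyl bromide, BrC(=O)C(=O)Br
Why: Acid halide formation through the catalytic Vilsmeier-type bromoiminium salt; the acyl bromide is chosen over the chloride so that bromide is the only halide present and exchange at the dibromo carbon is degenerate.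

Step 4
Reactants: 5 pentan-2-one; 4 3,3-dibromoprop-2-enoyl bromide
Product: 8 2-bromo-6-propyl-4H-pyran-4-one, via lithium pent-1-en-2-olate 6 (not isolated), via lithium diketonate 7 (not isolated)
Conditions: LiHMDS (2.05 equiv), THF, −78 °C, then 5 (2.05 equiv); then 4 (1.0 equiv), −78 °C to rt; then 60 °C
Reagents that add atoms: none
Why: The kinetic enolate 6 is acylated on carbon by 4 (addition–elimination at the acyl carbon, forming C4–C5), and a second equivalent of 6 deprotonates the resulting 1,3-diketone to the diketonate 7. On warming, the enolate oxygen on the former ketone carbon attacks the CBr2 carbon and one bromide leaves, which forms O1–C2 and gives the pyranone. The ring closes in a 6-endo-trig vinylic substitution, which can equally be viewed as an oxa-6π electrocyclisation of the s-cis,s-cis oxatriene followed by loss of bromide; both descriptions are allowed, and the closure is irreversible once bromide has left. The closest known reaction types are the acylation of ketone lithium enolates with acyl halides to 1,3-diketones, the substitution of one halide of β,β-dihalovinyl ketones by oxygen nucleophiles, and the closure of 1,3-diketones bearing a β-leaving-group enone to 4-pyranones. No stereocentre is formed. The step needs enolisation at the methyl group (kinetic deprotonation by a hindered amide at −78 °C), C- over O-acylation and attack at the acyl carbon and not at the dibromo carbon (lithium enolate, hard acyl bromide, low temperature). It also needs retention of exactly one bromine at C2, which is secured because after ring closure only bromide and non-nucleophilic hexamethyldisilazane remain. The constitution is fixed by geometry: the other diketonate oxygen could only close a four-membered ring, so the 2-bromo-4-pyranone and not a 2-pyranone must form.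

Step 5
Reactants: 8 2-bromo-6-propyl-4H-pyran-4-one
Product: 9 2,3,5-tribromo-6-propyl-4H-pyran-4-one
Conditions: Br2 (2.3 equiv), CH2Cl2, 0 °C to 40 °C, dark
Reagents that add atoms: bromine, BrBr
Why: Electrophilic bromination (addition–elimination) at C3 and C5, the beta carbons of the two ring enol ether units, as known for 4-pyranones; the HBr formed is harmless because bromide exchange at C2 is degenerate, and darkness suppresses radical attack on the side chain.

Step 6
Reactants: 9 2,3,5-tribromo-6-propyl-4H-pyran-4-one
Product: 10 2,3,5-tribromo-6-(1,1-dibromopropyl)-4H-pyran-4-one
Conditions: NBS (2.3 equiv), AIBN (10 mol%), PhCF3, 85 °C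
Reagents that add atoms: N-bromosuccinimide, O=C1CCC(=O)N1Br
Why: Wohl–Ziegler bromination; C1′ carries the only hydrogens whose abstraction gives a radical delocalised into C5=C6 and C4=O, the first bromine further stabilises the second radical at the same carbon, and the electron-poor ring disfavours ionisation of the intermediate monobromide and hence loss of HBr.

## Compound list

1 | ethyl glyoxylate (ethyl 2-oxoacetate) | CCOC(=O)C=O | starting material
2 | ethyl 3,3-dibromoprop-2-enoate | CCOC(=O)C=C(Br)Br | intermediate
3 | 3,3-dibromoprop-2-enoic acid | OC(=O)C=C(Br)Br | intermediate
4 | 3,3-dibromoprop-2-enoyl bromide | BrC(=O)C=C(Br)Br | intermediate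
5 | pentan-2-one | CCCC(C)=O | starting material
6 | lithium pent-1-en-2-olate | [Li+].[O-]C(=C)CCC | intermediate
7 | lithium (4Z)-1,1-dibromo-3-oxoocta-1,4-dien-5-olate (lithium diketonate) | [Li+].CCC/C([O-])=C/C(=O)C=C(Br)Br | intermediate
8 | 2-bromo-6-propyl-4H-pyran-4-one | CCCc1cc(=O)cc(Br)o1 | intermediate
9 | 2,3,5-tribromo-6-propyl-4H-pyran-4-one | CCCc1oc(Br)c(Br)c(=O)c1Br | intermediate
10 | 2,3,5-tribromo-6-(1,1-dibromopropyl)-4H-pyran-4-one | CCC(Br)(Br)c1oc(Br)c(Br)c(=O)c1Br | target

## Step count and risk

Total step count: 6. Longest linear sequence: 6 steps (1 to 2 to 3 to 4 to 8 to 9 to 10); pentan-2-one 5 enters at step 4.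

**Step 4 (key step).** The most likely failures are O-acylation of the enolate and partial loss of regiocontrol in the enolisation, which would give a branched diketone. Ring closure may also be slow, because the lithium chelate holds the diketonate in the U-shaped conformation in which the enolate oxygen and the CBr2 carbon are far apart; this would give time for intermolecular vinylic substitution and oligomerisation.
Fallback: set out from 4 and use a β-keto ester as a regiodefined nucleophile. Purchased tert-butyl 3-oxohexanoate would be C-acylated with 4 under soft enolisation (MgBr2·OEt2, i-Pr2NEt, CH2Cl2, 0 °C) to give tert-butyl 2-(3,3-dibromoprop-2-enoyl)-3-oxohexanoate F1. Trifluoroacetic acid in CH2Cl2 would cleave the tert-butyl ester, and the tricarbonyl acid would decarboxylate to the free diketone 1,1-dibromooct-1-ene-3,5-dione F2. Warming F2 with catalytic TsOH in toluene at 60 °C would close the ring with loss of HBr and return to the route at 8.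

**Step 6.** The monobromide may lose HBr to the propenyl compound, which would then add bromine and give a vicinal instead of a geminal dibromide. The second hydrogen abstraction may also be slow at a carbon that already bears bromine.
Fallback: set out from 9 and brominate through the lateral anion instead of the radical. LiHMDS in THF at −78 °C would deprotonate C1′ to the extended enolate, which would be trapped on C1′ with CBr4 to give 2,3,5-tribromo-6-(1-bromopropyl)-4H-pyran-4-one F3 (racemic). A second deprotonation and trapping under the same conditions would return to the route at 10.

**Step 5.** Substitution at C3, which is flanked by C2–Br and the carbonyl, may be sluggish. The reaction could then stop at the 5-bromo stage or, if forced, leak into ionic bromination of the side chain.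
Fallback: set out from 2 and bring the C3 bromine in with the three-carbon building block.
- Bromine addition to 2 under irradiation would give ethyl 2,3,3,3-tetrabromopropanoate F4 (racemic).
- Elimination of HBr with i-Pr2NEt would give ethyl 2,3,3-tribromoprop-2-enoate F5.
- De-ethylation with BBr3 would give 2,3,3-tribromoprop-2-enoic acid F6.
- Oxalyl bromide with catalytic DMF would give 2,3,3-tribromoprop-2-enoyl bromide F7.
- Annulation of F7 with 5 under the conditions of step 4 would give 2,3-dibromo-6-propyl-4H-pyran-4-one F8.
- One equivalent of bromine at the activated C5 would return to the route at 9.

**Step 2.** Hydroxide may attack the dibromo carbon in competition with saponification, with loss of a vinylic bromine.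
Fallback: set out from 2 and cleave the alkyl–oxygen bond instead of the acyl–oxygen bond. BBr3 in CH2Cl2 (−10 °C to rt) would de-ethylate the Lewis acid–ester complex with bromide as the only nucleophile, and aqueous work-up would return to the route at 3. This fallback makes no new compound (F0).

## Further compounds

F1 | step 4 | tert-butyl 2-(3,3-dibromoprop-2-enoyl)-3-oxohexanoate (racemic, enolised) | CCCC(=O)C(C(=O)OC(C)(C)C)C(=O)C=C(Br)Br
F2 | step 4 | 1,1-dibromooct-1-ene-3,5-dione | CCCC(=O)CC(=O)C=C(Br)Br
F3 | step 6 | 2,3,5-tribromo-6-(1-bromopropyl)-4H-pyran-4-one (racemic) | CCC(Br)c1oc(Br)c(Br)c(=O)c1Br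
F4 | step 5 | ethyl 2,3,3,3-tetrabromopropanoate (racemic) | CCOC(=O)C(Br)C(Br)(Br)Br
F5 | step 5 | ethyl 2,3,3-tribromoprop-2-enoate | CCOC(=O)C(Br)=C(Br)Br
F6 | step 5 | 2,3,3-tribromoprop-2-enoic acid | OC(=O)C(Br)=C(Br)Br
F7 | step 5 | 2,3,3-tribromoprop-2-enoyl bromide | BrC(=O)C(Br)=C(Br)Br
F8 | step 5 | 2,3-dibromo-6-propyl-4H-pyran-4-one | CCCc1cc(=O)c(Br)c(Br)o1
F0 | step 2 | none | none
A1 | alternative 1 | 4-hydroxy-6-propyl-2H-pyran-2-one | CCCc1cc(O)cc(=O)o1
A2 | alternative 1 | 3,5-dibromo-4-hydroxy-6-propyl-2H-pyran-2-one | CCCc1oc(=O)c(Br)c(O)c1Br
A3 | alternative 1 | 3,4,5-tribromo-6-propyl-2H-pyran-2-one | CCCc1oc(=O)c(Br)c(Br)c1Br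
A4 | alternative 2 | 4-oxo-6-propyl-4H-pyran-2-carboxylic acid | CCCc1cc(=O)cc(C(=O)O)o1
A5 | alternative 3 | 2,2-dimethyl-6-propyl-4H-1,3-dioxin-4-one | CCCC1=CC(=O)OC(C)(C)O1
A6 | alternative 3 | butanoylketene (3-oxohex-1-en-1-one) | CCCC(=O)C=C=O
A7 | alternative 3 | 1,1-dibromoethene (purchased) | C=C(Br)Br
A8 | alternative 3 | 2,2-dibromo-6-propyl-2,3-dihydro-4H-pyran-4-one | CCCC1=CC(=O)CC(Br)(Br)O1
A9 | alternative 3 | 3-butanoyl-4-hydroxy-6-propyl-2H-pyran-2-one | CCCC(=O)c1c(O)cc(CCC)oc1=O
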